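**Plan**

1. Locants (eudesmane): C1 = CHBr, C4 = C(=CH2), C5 = C(OH), C7 = CH carrying the triene (C11 is its first carbon), C10 = C(CH3). Ring A = C1–C5 + C10; ring B = C5–C10.
2. Retrosynthesis: the triene is cut at C12–C13 (cross-coupling) and traced through a C11≡C12 alkyne to a C7 ester. C4=CH2 comes from a C4 ketone, C1–Br from a C1 ketone (bromoalkene, then hydrogen-atom-transfer hydrogenation), and C5–OH from a 4-keto-Δ5-ene. Then C5–C10 and C7–C8 are cut together, which opens both rings to one chain, and the 4-oxo-2-enal end of that chain is traced to a 2,3-disubstituted furan (temporary ring).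
3. Enabling feature: in ring B the unit C8–C9–C10 carries no function, so it can be the carbonyl, α- and β-carbon of an enal. C5 and C7, 1,3-related across C6, each bear an sp2 carbon of the target (C4, C11) that can be a carbonyl. C5–C6–C7 is therefore the α,γ-bis-nucleophile of a 5-oxo-2-enoate, and a [3+3] Michael/aldol-condensation closes ring A (C5–C10) and then ring B (C7–C8).
4. Forward: furan + acrolein, allylation, oxidation, cross metathesis, furan photooxygenation, bicyclisation (ring A, then ring B). Adjustment follows at C7/C8, C1, C5 and C4, then chain extension at C11.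
5. Stereochemistry: C10 comes from the chiral amine catalyst in the key step. C7, C5 and C1 are then set one after the other on the α-face, opposite the axial C10 methyl group (H2, O2, H atom). Both triene alkenes come from syn hydro- and carbometallation.

Key step: step 6

**Step 1**
Reactants: 1 3-methylfuran; 2 acrolein
Product: 3 3-(3-methylfuran-2-yl)propanal
Conditions: AcOH (cat.), hydroquinone (cat.), excess 1, 23 °C
Reagents that add atoms: none
Why: Acid-catalysed Friedel–Crafts-type conjugate addition of the furan to acrolein; the free α-position next to the methyl group is the most nucleophilic site, so the chain should end up beside the methyl group.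

**Step 2**
Reactants: 3 3-(3-methylfuran-2-yl)propanal; 4 allylmagnesium bromide
Product: 5 (±)-1-(3-methylfuran-2-yl)hex-5-en-3-ol
Conditions: THF, −78 °C; then H2O
Reagents that add atoms: none
Why: Grignard 1,2-addition to the aldehyde; the new carbinol centre is racemic and is erased in step 3.

**Step 3**
Reactants: 5 (±)-1-(3-methylfuran-2-yl)hex-5-en-3-ol
Product: 6 1-(3-methylfuran-2-yl)hex-5-en-3-one
Conditions: Dess–Martin periodinane, CH2Cl2, 0 → 23 °C
Reagents that add atoms: none
Why: Dess–Martin oxidation under near-neutral conditions should give the β,γ-unsaturated ketone without moving the alkene into conjugation and without touching the furan.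

**Step 4**
Reactants: 6 1-(3-methylfuran-2-yl)hex-5-en-3-one; 7 methyl acrylate
Product: 8 methyl (E)-7-(3-methylfuran-2-yl)-5-oxohept-2-enoate
Conditions: second-generation Grubbs catalyst (3 mol%), CH2Cl2, 40 °C
Reagents that add atoms: none
Why: Olefin cross metathesis of a terminal alkene and an acrylate gives the E-enoate because the acrylate does not homodimerise and the E-isomer is the thermodynamic product; furan and ketone are inert.

**Step 5**
Reactants: 8 methyl (E)-7-(3-methylfuran-2-yl)-5-oxohept-2-enoate
Product: 11 methyl (2E,9E)-9-methyl-5,8,11-trioxoundeca-2,9-dienoate, via furan endoperoxide 9 (not isolated), via Z-oxoenal 10 (not isolated)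
Conditions: O2, hν (visible), tetraphenylporphyrin (cat.), CH2Cl2, −78 °C; Me2S, −78 → 23 °C; I2 (5 mol%), 23 °C
Reagents that add atoms: dioxygen, O=O
Why: [4+2] photooxygenation of the electron-rich furan by singlet oxygen, reduction of the endoperoxide to the Z-4-oxo-2-enal and iodine-catalysed Z-to-E isomerisation unmask the furan as C8 aldehyde, C9=C10 alkene and C1 ketone; the electron-poor enoate does not react with singlet oxygen.

**Step 6**
Reactants: 11 methyl (2E,9E)-9-methyl-5,8,11-trioxoundeca-2,9-dienoate
Product: 13 methyl (8aR)-8a-methyl-1,4-dioxo-1,2,3,4,8,8a-hexahydronaphthalene-6-carboxylate, via Michael adduct 12 (not isolated)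
Conditions: (S)-2-[diphenyl(trimethylsilyloxy)methyl]pyrrolidine (20 mol%), PhCO2H (20 mol%), toluene (0.02 M), 0 → 23 °C
Reagents that add atoms: none
Why: Proposed new method: the amine condenses with the C8 aldehyde to an E, s-trans iminium ion, the dienol of the 5-oxo-2-enoate adds through C5 to the β-carbon C10 (6-(enolendo)-exo-trig, closes ring A as the cyclohexane-1,4-dione 12), and after a proton shift the re-formed dienol attacks the C8 iminium ion through its γ-carbon C7 (6-exo-trig at C8=N, Mannich-type closure of ring B), whereupon β-elimination of the amine gives C7=C8 and frees the catalyst. The closest known reaction types are the amine-catalysed Michael/aldol-condensation [3+3] annulation of β-keto esters with enals and the iminium-catalysed Michael addition to β,β-disubstituted enals that sets all-carbon quaternary centres; new is that both partners sit in one chain and that the acceptor is a 4-oxo-2-enal. C10 is the only stereocentre that remains and is set by the catalyst: the CPh2(OSiMe3) group covers one face of the planar iminium ion, so C5 should bond to the open face of the E-alkene, which gives 10R, while C5 and C7 end as sp2 carbons. The step needs conjugate attack at C10: attack of C5 or C7 at C8 before ring A exists would need an eight- or ten-membered ring, attack at C9 a seven-membered ring, and iminium formation makes C10 the most electrophilic carbon, which should also outrun the five-ring aldol of C5 onto the C1 ketone and the uncatalysed addition. Loss of water to the through-conjugated dienone ester makes the sequence irreversible and drains the reversible side equilibria, and the quaternary C10 blocks aromatisation.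

**Step 7**
Reactants: 13 methyl (8aR)-8a-methyl-1,4-dioxo-1,2,3,4,8,8a-hexahydronaphthalene-6-carboxylate
Product: 14 methyl (6R,8aR)-8a-methyl-1,4-dioxo-1,2,3,4,6,7,8,8a-octahydronaphthalene-6-carboxylate
Conditions: H2 (1 atm, stopped after 1 equiv), 5% Pd/C, EtOAc, 0 °C
Reagents that add atoms: none
Why: Heterogeneous hydrogenation of the γ,δ-alkene of a linear dienone: C7=C8 is the less hindered and more electron-poor alkene, C5=C6 is shielded by the quaternary C10, and syn delivery of H2 to the α-face opposite the C10 methyl group sets the 7β-ester (7R in eudesmane locants).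

**Step 8**
Reactants: 14 methyl (6R,8aR)-8a-methyl-1,4-dioxo-1,2,3,4,6,7,8,8a-octahydronaphthalene-6-carboxylate
Product: 16 methyl (6R,8aR)-8a-methyl-4-oxo-1-(trifluoromethylsulfonyloxy)-3,4,6,7,8,8a-hexahydronaphthalene-6-carboxylate, via dipotassium bis-enolate 15 (not isolated)
Conditions: KN(SiMe3)2 (2.1 equiv), THF, −78 °C; N-(5-chloropyridin-2-yl)bis(trifluoromethanesulfonimide) (1.0 equiv), −78 °C; AcOH
Reagents that add atoms: N-(5-chloropyridin-2-yl)bis(trifluoromethanesulfonimide), O=S(=O)(N(c1ccc(Cl)cn1)S(=O)(=O)C(F)(F)F)C(F)(F)F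
Why: Site-selective enol triflate formation through a dianion: the first equivalent of base removes the acidic C7–H and locks the C4 carbonyl in an extended enolate, the second can only enolise the C1 ketone towards C2 because C10 is quaternary, the more basic C1 enolate is sulfonylated first, and protonation of the extended enolate at the less hindered C7 on the α-face should return the Δ5-enone bearing the 7β-ester.

**Step 9**
Reactants: 16 methyl (6R,8aR)-8a-methyl-4-oxo-1-(trifluoromethylsulfonyloxy)-3,4,6,7,8,8a-hexahydronaphthalene-6-carboxylate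
Product: 17 methyl (6R,8aR)-1-bromo-8a-methyl-4-oxo-3,4,6,7,8,8a-hexahydronaphthalene-6-carboxylate
Conditions: LiBr (2 equiv), [Cp*Ru(MeCN)3]OTf (5 mol%), 1,3-dimethylimidazolidin-2-one, 60 °C
Reagents that add atoms: lithium bromide, [Li+].[Br-]
Why: Ruthenium-catalysed triflate–halide exchange of an alkenyl triflate keeps the position of the alkene and is neutral, so enone and ester should survive.

**Step 10**
Reactants: 17 methyl (6R,8aR)-1-bromo-8a-methyl-4-oxo-3,4,6,7,8,8a-hexahydronaphthalene-6-carboxylate
Product: 19 methyl (4aS,6R,8aR)-1-bromo-4a-hydroxy-8a-methyl-4-oxo-3,4,4a,5,6,7,8,8a-octahydronaphthalene-6-carboxylate, via C5 hydroperoxide 18 (not isolated)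
Conditions: Mn(dpm)3 (10 mol%), PhSiH3 (2 equiv), O2 (1 atm), i-PrOH–CH2Cl2, 0 °C; then P(OEt)3
Reagents that add atoms: dioxygen, O=O
Why: Manganese-hydride conjugate reduction–α-oxygenation of an enone (Mukaiyama-type hydrogen-atom-transfer hydration): H goes to C6, the C5 radical or enolate is trapped by O2 on the α-face opposite the axial C10 methyl group, which sets 5α-OH and the trans ring fusion, the phosphite reduces the hydroperoxide, and the hindered bromoalkene should react more slowly than the enone.

**Step 11**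
Reactants: 19 methyl (4aS,6R,8aR)-1-bromo-4a-hydroxy-8a-methyl-4-oxo-3,4,4a,5,6,7,8,8a-octahydronaphthalene-6-carboxylate
Product: 20 methyl (1R,4aS,6R,8aR)-1-bromo-4a-hydroxy-8a-methyl-4-oxodecahydronaphthalene-6-carboxylate
Conditions: Mn(dpm)3 (15 mol%), PhSiH3 (2 equiv), t-BuOOH (1.5 equiv), i-PrOH, 23 °C, Ar
Reagents that add atoms: none
Why: Hydrogen-atom-transfer hydrogenation of a haloalkene without hydrogenolysis: H adds to C2 and the α-bromo radical at C1 should take the second H on the α-face anti to the axial C10 methyl group, so bromine ends equatorial (1β), which is also the more stable epimer.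

**Step 12**
Reactants: 20 methyl (1R,4aS,6R,8aR)-1-bromo-4a-hydroxy-8a-methyl-4-oxodecahydronaphthalene-6-carboxylate
Product: 21 methyl (1R,4aS,6R,8aR)-1-bromo-8a-methyl-4-oxo-4a-(triethylsilyloxy)decahydronaphthalene-6-carboxylate
Conditions: Et3SiOTf, 2,6-lutidine, CH2Cl2, −78 → 0 °C
Reagents that add atoms: triethylsilyl trifluoromethanesulfonate, CC[Si](CC)(CC)OS(=O)(=O)C(F)(F)F
Why: Silylation of the tertiary alcohol by a silyl triflate; the ether blocks the Grob-type fragmentation open to a C5 alkoxide (C1–Br is antiperiplanar to C5–C10) and the α-ketol shift.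

**Step 13**
Reactants: 21 methyl (1R,4aS,6R,8aR)-1-bromo-8a-methyl-4-oxo-4a-(triethylsilyloxy)decahydronaphthalene-6-carboxylate
Product: 22 methyl (1R,4aR,6R,8aR)-1-bromo-8a-methyl-4-methylidene-4a-(triethylsilyloxy)decahydronaphthalene-6-carboxylate
Conditions: Zn, CH2Br2, TiCl4, THF (pre-aged reagent); then 21, CH2Cl2, 0 → 23 °C
Reagents that add atoms: dibromomethane, BrCBr
Why: Takai–Lombardo methylenation: the non-basic gem-dimetallic reagent methylenates hindered, enolisable ketones, leaves ester, silyl ether and secondary bromide alone and avoids an enolate γ to the bromide.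

**Step 14**
Reactants: 22 methyl (1R,4aR,6R,8aR)-1-bromo-8a-methyl-4-methylidene-4a-(triethylsilyloxy)decahydronaphthalene-6-carboxylate
Product: 23 (1R,4aR,6R,8aR)-1-bromo-8a-methyl-4-methylidene-4a-(triethylsilyloxy)decahydronaphthalene-6-carbaldehyde
Conditions: i-Bu2AlH (1.1 equiv), CH2Cl2, −78 °C; then H2O
Reagents that add atoms: none
Why: Partial ester reduction by i-Bu2AlH at low temperature stops at the tetrahedral aluminium acetal, which gives the aldehyde on work-up.

**Step 15**
Reactants: 23 (1R,4aR,6R,8aR)-1-bromo-8a-methyl-4-methylidene-4a-(triethylsilyloxy)decahydronaphthalene-6-carbaldehyde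
Product: 24 [(1R,4aR,6R,8aR)-1-bromo-6-ethynyl-8a-methyl-4-methylidenedecahydronaphthalen-4a-yl]oxy(triethyl)silane
Conditions: dimethyl (1-diazo-2-oxopropyl)phosphonate, K2CO3, MeOH, 0 → 23 °C
Reagents that add atoms: dimethyl (1-diazo-2-oxopropyl)phosphonate, COP(=O)(OC)C(=[N+]=[N-])C(C)=O
Why: Seyferth–Gilbert homologation in the Ohira–Bestmann form turns the aldehyde into the terminal alkyne (C11≡C12) under mild carbonate base; any epimerisation at C7 returns the equatorial 7β-isomer.

**Step 16**
Reactants: 25 2-methylbut-1-en-3-yne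
Product: 27 (E)-1-bromo-3-methylbuta-1,3-diene, via alkenylzirconocene 26 (not isolated)
Conditions: Cp2Zr(H)Cl, THF, 23 °C; N-bromosuccinimide, 0 °C
Reagents that add atoms: N-bromosuccinimide, O=C1CCC(=O)N1Br
Why: Syn hydrozirconation of the alkyne of the enyne places zirconium at the terminus and bromination of the C–Zr bond with retention gives the E-dienyl bromide.

**Step 17**
Reactants: 24 [(1R,4aR,6R,8aR)-1-bromo-6-ethynyl-8a-methyl-4-methylidenedecahydronaphthalen-4a-yl]oxy(triethyl)silane; 27 (E)-1-bromo-3-methylbuta-1,3-diene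
Product: 29 [(1R,4aR,6R,8aR)-1-bromo-8a-methyl-4-methylidene-6-[(2E,4E)-6-methylhepta-2,4,6-trien-2-yl]decahydronaphthalen-4a-yl]oxy(triethyl)silane, via alkenylalane 28 (not isolated)
Conditions: AlMe3 (2 equiv), Cp2ZrCl2 (25 mol%), CH2Cl2, 0 → 23 °C; then 27, Pd(PPh3)4 (5 mol%), ZnCl2 (20 mol%), THF, 23 °C
Reagents that add atoms: trimethylaluminium, C[Al](C)C
Why: Zirconium-catalysed syn carboalumination adds CH3 to C11 and aluminium to C12 and so fixes the E-trisubstituted alkene, and the Negishi-type palladium-catalysed coupling of the alkenylalane and the E-bromide proceeds with retention at both partners.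

**Step 18**
Reactants: 29 [(1R,4aR,6R,8aR)-1-bromo-8a-methyl-4-methylidene-6-[(2E,4E)-6-methylhepta-2,4,6-trien-2-yl]decahydronaphthalen-4a-yl]oxy(triethyl)silane
Product: 30 (1R,4aR,6R,8aR)-1-bromo-8a-methyl-4-methylidene-6-[(2E,4E)-6-methylhepta-2,4,6-trien-2-yl]decahydronaphthalen-4a-ol
Conditions: Bu4NF, AcOH (1:1), THF, 0 °C
Reagents that add atoms: none
Why: Fluoride-mediated desilylation buffered by acetic acid frees the tertiary allylic alcohol without building up the alkoxide (no fragmentation) and without strong acid (no allylic ionisation).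

**Compound list**

1 | 3-methylfuran | Cc1ccoc1 | starting material
2 | acrolein | C=CC=O | starting material
3 | 3-(3-methylfuran-2-yl)propanal | Cc1ccoc1CCC=O | intermediate
4 | allylmagnesium bromide | C=CC[Mg]Br | starting material
5 | (±)-1-(3-methylfuran-2-yl)hex-5-en-3-ol | Cc1ccoc1CCC(O)CC=C | intermediate
6 | 1-(3-methylfuran-2-yl)hex-5-en-3-one | Cc1ccoc1CCC(=O)CC=C | intermediate
7 | methyl acrylate | C=CC(=O)OC | starting material
8 | methyl (E)-7-(3-methylfuran-2-yl)-5-oxohept-2-enoate | Cc1ccoc1CCC(=O)C/C=C/C(=O)OC | intermediate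
9 | methyl (E)-7-(6-methyl-2,3,7-trioxabicyclo[2.2.1]hept-5-en-1-yl)-5-oxohept-2-enoate (racemic endoperoxide) | CC1=CC2OOC1(CCC(=O)C/C=C/C(=O)OC)O2 | intermediate
10 | methyl (2E,9Z)-9-methyl-5,8,11-trioxoundeca-2,9-dienoate | O=C/C=C(/C)C(=O)CCC(=O)C/C=C/C(=O)OC | intermediate
11 | methyl (2E,9E)-9-methyl-5,8,11-trioxoundeca-2,9-dienoate | O=C/C=C(\C)C(=O)CCC(=O)C/C=C/C(=O)OC | intermediate
12 | methyl (E)-3-[(2R)-2-methyl-3,6-dioxo-2-(2-oxoethyl)cyclohexyl]prop-2-enoate (epimers at the enolisable ring CH) | O=CC[C@@]1(C)C(=O)CCC(=O)C1/C=C/C(=O)OC | intermediate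
13 | methyl (8aR)-8a-methyl-1,4-dioxo-1,2,3,4,8,8a-hexahydronaphthalene-6-carboxylate | COC(=O)C1=CC[C@@]2(C)C(=O)CCC(=O)C2=C1 | intermediate
14 | methyl (6R,8aR)-8a-methyl-1,4-dioxo-1,2,3,4,6,7,8,8a-octahydronaphthalene-6-carboxylate | COC(=O)[C@@H]1CC[C@@]2(C)C(=O)CCC(=O)C2=C1 | intermediate
15 | dipotassium bis-enolate of 14 (C1 enolate and C4–C7 extended enolate) | COC(=O)C1CC[C@@]2(C)C([O-])=CCC([O-])=C2C=1.[K+].[K+] | intermediate
16 | methyl (6R,8aR)-8a-methyl-4-oxo-1-(trifluoromethylsulfonyloxy)-3,4,6,7,8,8a-hexahydronaphthalene-6-carboxylate | COC(=O)[C@@H]1CC[C@@]2(C)C(OS(=O)(=O)C(F)(F)F)=CCC(=O)C2=C1 | intermediate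
17 | methyl (6R,8aR)-1-bromo-8a-methyl-4-oxo-3,4,6,7,8,8a-hexahydronaphthalene-6-carboxylate | COC(=O)[C@@H]1CC[C@@]2(C)C(Br)=CCC(=O)C2=C1 | intermediate
18 | methyl (4aS,6R,8aR)-1-bromo-4a-hydroperoxy-8a-methyl-4-oxo-3,4,4a,5,6,7,8,8a-octahydronaphthalene-6-carboxylate | COC(=O)[C@@H]1CC[C@@]2(C)C(Br)=CCC(=O)[C@]2(OO)C1 | intermediate
19 | methyl (4aS,6R,8aR)-1-bromo-4a-hydroxy-8a-methyl-4-oxo-3,4,4a,5,6,7,8,8a-octahydronaphthalene-6-carboxylate | COC(=O)[C@@H]1CC[C@@]2(C)C(Br)=CCC(=O)[C@]2(O)C1 | intermediate
20 | methyl (1R,4aS,6R,8aR)-1-bromo-4a-hydroxy-8a-methyl-4-oxodecahydronaphthalene-6-carboxylate | COC(=O)[C@@H]1CC[C@@]2(C)[C@H](Br)CCC(=O)[C@]2(O)C1 | intermediate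
21 | methyl (1R,4aS,6R,8aR)-1-bromo-8a-methyl-4-oxo-4a-(triethylsilyloxy)decahydronaphthalene-6-carboxylate | COC(=O)[C@@H]1CC[C@@]2(C)[C@H](Br)CCC(=O)[C@]2(O[Si](CC)(CC)CC)C1 | intermediate
22 | methyl (1R,4aR,6R,8aR)-1-bromo-8a-methyl-4-methylidene-4a-(triethylsilyloxy)decahydronaphthalene-6-carboxylate | COC(=O)[C@@H]1CC[C@@]2(C)[C@H](Br)CCC(=C)[C@]2(O[Si](CC)(CC)CC)C1 | intermediate
23 | (1R,4aR,6R,8aR)-1-bromo-8a-methyl-4-methylidene-4a-(triethylsilyloxy)decahydronaphthalene-6-carbaldehyde | O=C[C@@H]1CC[C@@]2(C)[C@H](Br)CCC(=C)[C@]2(O[Si](CC)(CC)CC)C1 | intermediate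
24 | [(1R,4aR,6R,8aR)-1-bromo-6-ethynyl-8a-methyl-4-methylidenedecahydronaphthalen-4a-yl]oxy(triethyl)silane | C#C[C@@H]1CC[C@@]2(C)[C@H](Br)CCC(=C)[C@]2(O[Si](CC)(CC)CC)C1 | intermediate
25 | 2-methylbut-1-en-3-yne | C=C(C)C#C | starting material
26 | chloro[(1E)-3-methylbuta-1,3-dienyl]zirconocene | C=C(C)/C=C/[Zr](Cl)(C1C=CC=C1)C1C=CC=C1 | intermediate
27 | (E)-1-bromo-3-methylbuta-1,3-diene | C=C(C)/C=C/Br | intermediate
28 | dimethyl[(E)-2-(decalinyl)prop-1-enyl]alane from 24 (Al on C12, CH3 on C11, cis to each other) | C[Al](C)/C=C(\C)[C@@H]1CC[C@@]2(C)[C@H](Br)CCC(=C)[C@]2(O[Si](CC)(CC)CC)C1 | intermediate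
29 | [(1R,4aR,6R,8aR)-1-bromo-8a-methyl-4-methylidene-6-[(2E,4E)-6-methylhepta-2,4,6-trien-2-yl]decahydronaphthalen-4a-yl]oxy(triethyl)silane | C=C(C)/C=C/C=C(\C)[C@@H]1CC[C@@]2(C)[C@H](Br)CCC(=C)[C@]2(O[Si](CC)(CC)CC)C1 | intermediate
30 | (1R,4aR,6R,8aR)-1-bromo-8a-methyl-4-methylidene-6-[(2E,4E)-6-methylhepta-2,4,6-trien-2-yl]decahydronaphthalen-4a-ol | C=C(C)/C=C/C=C(\C)[C@@H]1CC[C@@]2(C)[C@H](Br)CCC(=C)[C@]2(O)C1 | target

**Step count**

Total step count: 18. Longest linear sequence: 17 (steps 1–15, 17, 18).

**Steps most likely to fail**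

Step 6. What may go wrong is poor facial selectivity, through E/Z scrambling of the iminium ion or an uncatalysed background addition, or a stalled second ring closure. The fallback uses textbook reactions and a resolution and sets out from 11.
- Catalytic Cs2CO3 in MeCN brings about the intramolecular Michael addition and gives the racemic cyclohexanedione aldehyde F1, which is isolated.
- Piperidinium acetate in toluene with removal of water closes ring B by Knoevenagel-type aldol condensation to the racemic dienedione ester F2.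
- Hydrogenation as in step 7 gives the racemic enedione ester F3.
- Ketalisation of the more reactive saturated C1 ketone by (2R,3R)-butane-2,3-diol (TsOH, benzene, water removal) gives two diastereomeric ketals that are separated by chromatography.
- The (6R,8aR)-ketal F4 is hydrolysed (aq. HCl, acetone), and the route is rejoined at 14.

Step 8. What may go wrong is sulfonylation at the oxygen atoms of the extended enolate, incomplete second deprotonation, or protonation of the extended enolate at C5 so that the alkene leaves conjugation with the ketone. The fallback brings bromine in through a C1 radical instead of a bromoalkene and sets out from 14.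
- NaBH4 (EtOH, 0 °C) reduces only the saturated C1 ketone from the α-face to the 1β-alcohol F5.
- Conjugate reduction–α-oxygenation as in step 10 gives the 1β,5α-diol F6.
- Methyl chlorooxoacetate (Et3N, DMAP) acylates only the secondary alcohol to the mixed oxalate F7.
- Et3SiOTf and 2,6-lutidine give the silyl ether F8.
- One equivalent of aqueous CsOH cleaves the oxalate methyl ester to the caesium oxalate F9.
- Blue-light photoredox double decarboxylation forms the C1 radical. Conditions: [Ir{dF(CF3)ppy}2(dtbbpy)]PF6, diethyl bromomalonate, water, 1,2-dimethoxyethane, 60 °C. This extends the known radical deoxychlorination of such oxalates.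
- The α-face of that radical is covered by the axial 5α-silyloxy group, so bromine-atom transfer on the β-face should give 21, where the route is rejoined.

Step 11. What may go wrong is delivery of the second hydrogen atom to the β-face (axial bromide), loss of a bromine atom from the radical intermediate, or slow hydrogen-atom transfer to the hindered alkene. The fallback replaces radical hydrogenation by hydroxyl-directed hydrogenation and sets out from 19. With [Ir(cod)(PCy3)(py)]PF6 under H2 (1 atm) in CH2Cl2 the 5α-hydroxyl group binds iridium. Both hydrogens are then added syn to the α-face of C1=C2, which places bromine β. The route is rejoined at 20, and no new compound is made.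

**Further compounds**

F1 | step 6 | racemic methyl (E)-3-[2-methyl-3,6-dioxo-2-(2-oxoethyl)cyclohexyl]prop-2-enoate | O=CCC1(C)C(=O)CCC(=O)C1/C=C/C(=O)OC
F2 | step 6 | racemic methyl 8a-methyl-1,4-dioxo-1,2,3,4,8,8a-hexahydronaphthalene-6-carboxylate | COC(=O)C1=CCC2(C)C(=O)CCC(=O)C2=C1
F3 | step 6 | racemic methyl 8a-methyl-1,4-dioxo-1,2,3,4,6,7,8,8a-octahydronaphthalene-6-carboxylate (ester cis to the methyl group) | COC(=O)C1CCC2(C)C(=O)CCC(=O)C2=C1
F4 | step 6 | C1 ketal of 14 formed from (2R,3R)-butane-2,3-diol | COC(=O)[C@@H]1CC[C@@]2(C)C3(CCC(=O)C2=C1)O[C@H](C)[C@@H](C)O3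
F5 | step 8 | methyl (1R,6R,8aR)-1-hydroxy-8a-methyl-4-oxo-1,2,3,4,6,7,8,8a-octahydronaphthalene-6-carboxylate | COC(=O)[C@@H]1CC[C@@]2(C)[C@H](O)CCC(=O)C2=C1
F6 | step 8 | methyl (1R,4aS,6R,8aS)-1,4a-dihydroxy-8a-methyl-4-oxodecahydronaphthalene-6-carboxylate | COC(=O)[C@@H]1CC[C@@]2(C)[C@H](O)CCC(=O)[C@]2(O)C1
F7 | step 8 | C1 methyl oxalate of F6 | COC(=O)[C@@H]1CC[C@@]2(C)[C@H](OC(=O)C(=O)OC)CCC(=O)[C@]2(O)C1
F8 | step 8 | C5 triethylsilyl ether of F7 | COC(=O)[C@@H]1CC[C@@]2(C)[C@H](OC(=O)C(=O)OC)CCC(=O)[C@]2(O[Si](CC)(CC)CC)C1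
F9 | step 8 | caesium oxalate from F8 | COC(=O)[C@@H]1CC[C@@]2(C)[C@H](OC(=O)C(=O)[O-])CCC(=O)[C@]2(O[Si](CC)(CC)CC)C1.[Cs+]
F0 | step 11 | none | none
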